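**Retrosynthetic overview**
1. Target 11 ⇐ 10 by removal of the 4'-O-MOM group.
2. 10 ⇐ 7 by a Eu(III)-catalysed para-Claisen–Cope rearrangement: the 5-O-prenyl group travels O5 → C6 → C8 and unmasks the 5-OH.
3. 7 ⇐ 6 by a new organocatalytic enantioselective 6-endo oxa-Michael ring closure (O1–C2 bond, C2 = S). Only one free OH is present in 6, so the regiochemistry is fixed.
4. 6 ⇐ 3 + 4 (Claisen–Schmidt); 3 ⇐ 1 + 2 (mono-O-prenylation of a symmetric diphenol).
5. Rings A and B are bought as arenes; the pyranone ring C is the only ring formed (step 3).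

**Assumptions**
- 1 and 4 are catalogue compounds.
- Catalyst for step 3 ("cat-A", pre-formed; the SMILES omits its configuration): 1-[3,5-bis(trifluoromethyl)phenyl]-3-(3,3-dimethyl-1-{[tris(4-methoxyphenyl)-λ5-phosphanylidene]amino}butan-2-yl)thiourea, SMILES COc1ccc(cc1)P(=NCC(NC(=S)Nc1cc(cc(c1)C(F)(F)F)C(F)(F)F)C(C)(C)C)(c1ccc(OC)cc1)c1ccc(OC)cc1.
- The sense of induction of the new step cannot be predicted with certainty. The enantiomer of the catalyst (from D- or L-tert-leucine) is chosen after a first run so that the (2S) product is formed. (2S)-Flavanones show a negative Cotton effect near 290 nm and a positive one near 330 nm.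

**Route**

Step 1
Reactants: 1 1-(2,6-dihydroxy-4-methoxyphenyl)ethan-1-one; 2 1-bromo-3-methylbut-2-ene (prenyl bromide)
Product: 3 1-[2-hydroxy-4-methoxy-6-(3-methylbut-2-en-1-yloxy)phenyl]ethan-1-one
Conditions: 2 (1.1 equiv), K2CO3 (1.5 equiv), acetone, reflux, 6 h
Reagents that add atoms: none
Why: Williamson O-alkylation; the two OH groups of 1 are equivalent, and after the first alkylation the remaining OH is locked in a strong hydrogen bond to the acetyl C=O, so the reaction stops at the mono-ether and K2CO3/acetone favours O- over C-prenylation.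

Step 2
Reactants: 3 1-[2-hydroxy-4-methoxy-6-(3-methylbut-2-en-1-yloxy)phenyl]ethan-1-one; 4 4-(methoxymethoxy)benzaldehyde
Product: 6 (E)-1-[2-hydroxy-4-methoxy-6-(3-methylbut-2-en-1-yloxy)phenyl]-3-[4-(methoxymethoxy)phenyl]prop-2-en-1-one, via aldol adduct 5 (not isolated)
Conditions: KOH (50% aq, 5 equiv, base only, not consumed), EtOH, 0 °C to rt, 36 h; cold citric acid to pH 5–6; remove any racemic flavanone by chromatography or crystallisation
Reagents that add atoms: none
Why: Claisen–Schmidt (crossed aldol) condensation with a non-enolisable aldehyde, where E1cB dehydration of 5 gives the conjugated (E)-enone, which rests as the stable chalcone phenoxide in strong base and so does not ring-close before the cold, mildly acidic quench; MOM and prenyl ethers are base-stable.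

Step 3
Reactants: 6 (E)-1-[2-hydroxy-4-methoxy-6-(3-methylbut-2-en-1-yloxy)phenyl]-3-[4-(methoxymethoxy)phenyl]prop-2-en-1-one
Product: 7 (2S)-7-methoxy-2-[4-(methoxymethoxy)phenyl]-5-(3-methylbut-2-en-1-yloxy)-2,3-dihydro-4H-chromen-4-one
Conditions: cat-A (10 mol %, the enantiomer that gives the 2S flavanone), toluene (0.1 M), −20 °C, 24–48 h; AcOH quench at −20 °C; recrystallise to raise ee if needed
Reagents that add atoms: none
Why: Proposed new method: a bifunctional iminophosphorane (BIMP) superbase–thiourea catalyst is applied to an unactivated 2'-hydroxychalcone (no α-ester activating group), which to my knowledge has not been shown; the iminophosphorane deprotonates the chelated 2'-OH to a tight aminophosphonium phenoxide ion pair while the thiourea N–H pair binds and polarises the enone C=O, so the phenoxide oxygen adds 6-endo-trig to one enantiotopic face of the β-carbon inside the chiral pocket (this C–O bond formation sets C2 as S) and the enolate is protonated at C3 by the P–NH+ unit to release the catalyst; the 6'-prenyloxy group twists the aroyl unit out of conjugation so ring closure is exergonic, the product has no acidic OH to sequester the base, and at −20 °C with an acid quench the retro-oxa-Michael (racemisation) channel is slow; the closest known reaction types are BIMP-catalysed intramolecular oxa-Michael additions of alcohols to α,β-unsaturated esters and amides and the tertiary-amine–thiourea cyclisation of α-alkoxycarbonyl-activated 2'-hydroxychalcones to flavanones.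

Step 4
Reactants: 7 (2S)-7-methoxy-2-[4-(methoxymethoxy)phenyl]-5-(3-methylbut-2-en-1-yloxy)-2,3-dihydro-4H-chromen-4-one
Product: 10 (2S)-5-hydroxy-7-methoxy-2-[4-(methoxymethoxy)phenyl]-8-(3-methylbut-2-en-1-yl)-2,3-dihydro-4H-chromen-4-one, via ortho-dienone 8 (not isolated), via para-dienone 9 (not isolated)
Conditions: Eu(fod)3 (10 mol %), NaHCO3 (1 equiv, acid scavenger, unchanged), PhCl, 85 °C, 18–24 h
Reagents that add atoms: none
Why: Eu(III)-catalysed aromatic para-Claisen–Cope rearrangement, in which chelation of Eu between C4=O and O5 triggers the [3,3] shift of the prenyl group to C6 (reverse-prenyl dienone 8), a second [3,3] (Cope) shift carries it to C8 with the normal prenyl restored (dienone 9), and tautomerisation gives the chelated 5-phenol; C2 is not involved and no base strong enough for ring opening is present, so (S) is retained.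

Step 5
Reactants: 10 (2S)-5-hydroxy-7-methoxy-2-[4-(methoxymethoxy)phenyl]-8-(3-methylbut-2-en-1-yl)-2,3-dihydro-4H-chromen-4-one
Product: 11 (2S)-5-hydroxy-2-(4-hydroxyphenyl)-7-methoxy-8-(3-methylbut-2-en-1-yl)-2,3-dihydro-4H-chromen-4-one (Mundulea flavanone B)
Conditions: HCl (3 M aq, catalytic role), MeOH, 40 °C, 2–4 h
Reagents that add atoms: none
Why: acid-catalysed solvolysis of the MOM acetal; the C8 prenyl group is flanked by OMe and the ring oxygen (no free ortho-OH), so it cannot cyclise to a chroman, and dilute acid at 40 °C does not open the flavanone ring, so C2 stays (S).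

**Compound list**
1 | 1-(2,6-dihydroxy-4-methoxyphenyl)ethan-1-one | CC(=O)c1c(O)cc(OC)cc1O | starting material
2 | 1-bromo-3-methylbut-2-ene (prenyl bromide) | CC(C)=CCBr | starting material
3 | 1-[2-hydroxy-4-methoxy-6-(3-methylbut-2-en-1-yloxy)phenyl]ethan-1-one | CC(=O)c1c(O)cc(OC)cc1OCC=C(C)C | intermediate
4 | 4-(methoxymethoxy)benzaldehyde | COCOc1ccc(C=O)cc1 | starting material
5 | 3-hydroxy-1-[2-hydroxy-4-methoxy-6-(3-methylbut-2-en-1-yloxy)phenyl]-3-[4-(methoxymethoxy)phenyl]propan-1-one (racemic aldol adduct; not isolated) | COCOc1ccc(cc1)C(O)CC(=O)c1c(O)cc(OC)cc1OCC=C(C)C | intermediate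
6 | (E)-1-[2-hydroxy-4-methoxy-6-(3-methylbut-2-en-1-yloxy)phenyl]-3-[4-(methoxymethoxy)phenyl]prop-2-en-1-one | COCOc1ccc(/C=C/C(=O)c2c(O)cc(OC)cc2OCC=C(C)C)cc1 | intermediate
7 | (2S)-7-methoxy-2-[4-(methoxymethoxy)phenyl]-5-(3-methylbut-2-en-1-yloxy)-2,3-dihydro-4H-chromen-4-one | COc1cc(OCC=C(C)C)c2c(c1)O[C@H](c1ccc(OCOC)cc1)CC2=O | intermediate
8 | (2S)-7-methoxy-2-[4-(methoxymethoxy)phenyl]-6-(2-methylbut-3-en-2-yl)-2,3-dihydro-4H-chromene-4,5(6H)-dione (ortho-dienone; C6 epimers; not isolated) | COC1=CC2=C(C(=O)C1C(C)(C)C=C)C(=O)C[C@@H](c1ccc(OCOC)cc1)O2 | intermediate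
9 | (2S)-7-methoxy-2-[4-(methoxymethoxy)phenyl]-8-(3-methylbut-2-en-1-yl)-2,3-dihydro-4H-chromene-4,5(8H)-dione (para-dienone; C8 epimers; not isolated) | COC1=CC(=O)C2=C(C1CC=C(C)C)O[C@H](c1ccc(OCOC)cc1)CC2=O | intermediate
10 | (2S)-5-hydroxy-7-methoxy-2-[4-(methoxymethoxy)phenyl]-8-(3-methylbut-2-en-1-yl)-2,3-dihydro-4H-chromen-4-one | COc1cc(O)c2c(c1CC=C(C)C)O[C@H](c1ccc(OCOC)cc1)CC2=O | intermediate
11 | (2S)-5-hydroxy-2-(4-hydroxyphenyl)-7-methoxy-8-(3-methylbut-2-en-1-yl)-2,3-dihydro-4H-chromen-4-one (Mundulea flavanone B) | COc1cc(O)c2c(c1CC=C(C)C)O[C@H](c1ccc(O)cc1)CC2=O | target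

**Totals**
Total step count: 5. Longest linear sequence: 5 steps (1 → 3 → 6 → 7 → 10 → 11).

**Three steps most likely to fail**

Step 3 (new asymmetric oxa-Michael). The risks are low ee, slow turnover, or erosion of ee by base-mediated retro-Michael. The fallback uses known chemistry and sets the stereocentre by Rh(I)-catalysed asymmetric 1,4-addition of an arylboronic acid to a chromone. It sets out from 3. Condensation with N,N-dimethylformamide dimethyl acetal (toluene, 90 °C) gives the enaminone (E)-3-(dimethylamino)-1-[2-hydroxy-4-methoxy-6-(3-methylbut-2-en-1-yloxy)phenyl]prop-2-en-1-one F1. This closes with loss of dimethylamine (AcOH, EtOH, 50 °C) to 7-methoxy-5-(3-methylbut-2-en-1-yloxy)-4H-chromen-4-one F2. Addition of commercial 4-(methoxymethoxy)phenylboronic acid (COCOc1ccc(B(O)O)cc1) with a Rh(I)/electron-poor chiral bisphosphine catalyst (MeO-F12-BIPHEP type, the enantiomer that gives 2S; toluene/H2O, rt to 40 °C) gives 7, where the route is rejoined.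

Step 4 (Claisen–Cope). The risks are that dienone 8 tautomerises to the 6-(1,1-dimethylallyl) phenol instead of undergoing the Cope shift, or that ee erodes at 85 °C. The fallback installs the C8 prenyl group by halogenation and cross-coupling instead of a sigmatropic shift. It sets out from 1.
- Mono-protection (MOMCl, K2CO3, acetone) gives 1-[2-hydroxy-4-methoxy-6-(methoxymethoxy)phenyl]ethan-1-one F3.
- Claisen–Schmidt condensation with 4 as in step 2 gives (E)-1-[2-hydroxy-4-methoxy-6-(methoxymethoxy)phenyl]-3-[4-(methoxymethoxy)phenyl]prop-2-en-1-one F4.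
- Cyclisation as in step 3 gives (2S)-7-methoxy-5-(methoxymethoxy)-2-[4-(methoxymethoxy)phenyl]-2,3-dihydro-4H-chromen-4-one F5.
- Iodination (NIS, DMF, rt) at the less hindered C8 of the 5,7-dialkoxy ring gives (2S)-8-iodo-7-methoxy-5-(methoxymethoxy)-2-[4-(methoxymethoxy)phenyl]-2,3-dihydro-4H-chromen-4-one F6; any 6-iodo isomer is removed by chromatography.
- Stille coupling with tributyl(3-methylbut-2-en-1-yl)stannane (CCCC[Sn](CCCC)(CCCC)CC=C(C)C; Pd(PPh3)4, DMF, 80 °C) gives (2S)-7-methoxy-5-(methoxymethoxy)-2-[4-(methoxymethoxy)phenyl]-8-(3-methylbut-2-en-1-yl)-2,3-dihydro-4H-chromen-4-one F7.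
- Removal of both MOM groups under the step 5 conditions comes back to the route at 11.

Step 5 (acidic MOM removal). The risks are Markovnikov addition of MeOH or HCl to the prenyl alkene, or acid-catalysed ring opening that erodes ee. The fallback replaces the acid-labile group by an allyl ether that is removed under neutral Pd(0) conditions. It sets out from 3. Claisen–Schmidt condensation with commercial 4-(allyloxy)benzaldehyde (C=CCOc1ccc(C=O)cc1) gives (E)-3-[4-(allyloxy)phenyl]-1-[2-hydroxy-4-methoxy-6-(3-methylbut-2-en-1-yloxy)phenyl]prop-2-en-1-one F8. The step 3 cyclisation gives (2S)-2-[4-(allyloxy)phenyl]-7-methoxy-5-(3-methylbut-2-en-1-yloxy)-2,3-dihydro-4H-chromen-4-one F9. The step 4 rearrangement gives (2S)-2-[4-(allyloxy)phenyl]-5-hydroxy-7-methoxy-8-(3-methylbut-2-en-1-yl)-2,3-dihydro-4H-chromen-4-one F10; the simple allyl aryl ether does not rearrange at 85 °C. Deallylation (Pd(PPh3)4 cat., N-methylaniline, THF, rt) comes back to the route at 11.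

Further compounds
F1 | step 3 | (E)-3-(dimethylamino)-1-[2-hydroxy-4-methoxy-6-(3-methylbut-2-en-1-yloxy)phenyl]prop-2-en-1-one | CN(C)/C=C/C(=O)c1c(O)cc(OC)cc1OCC=C(C)C
F2 | step 3 | 7-methoxy-5-(3-methylbut-2-en-1-yloxy)-4H-chromen-4-one | COc1cc(OCC=C(C)C)c2c(c1)occc2=O
F3 | step 4 | 1-[2-hydroxy-4-methoxy-6-(methoxymethoxy)phenyl]ethan-1-one | CC(=O)c1c(O)cc(OC)cc1OCOC
F4 | step 4 | (E)-1-[2-hydroxy-4-methoxy-6-(methoxymethoxy)phenyl]-3-[4-(methoxymethoxy)phenyl]prop-2-en-1-one | COCOc1ccc(/C=C/C(=O)c2c(O)cc(OC)cc2OCOC)cc1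
F5 | step 4 | (2S)-7-methoxy-5-(methoxymethoxy)-2-[4-(methoxymethoxy)phenyl]-2,3-dihydro-4H-chromen-4-one | COc1cc(OCOC)c2c(c1)O[C@H](c1ccc(OCOC)cc1)CC2=O
F6 | step 4 | (2S)-8-iodo-7-methoxy-5-(methoxymethoxy)-2-[4-(methoxymethoxy)phenyl]-2,3-dihydro-4H-chromen-4-one | COc1cc(OCOC)c2c(c1I)O[C@H](c1ccc(OCOC)cc1)CC2=O
F7 | step 4 | (2S)-7-methoxy-5-(methoxymethoxy)-2-[4-(methoxymethoxy)phenyl]-8-(3-methylbut-2-en-1-yl)-2,3-dihydro-4H-chromen-4-one | COc1cc(OCOC)c2c(c1CC=C(C)C)O[C@H](c1ccc(OCOC)cc1)CC2=O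
F8 | step 5 | (E)-3-[4-(allyloxy)phenyl]-1-[2-hydroxy-4-methoxy-6-(3-methylbut-2-en-1-yloxy)phenyl]prop-2-en-1-one | C=CCOc1ccc(/C=C/C(=O)c2c(O)cc(OC)cc2OCC=C(C)C)cc1
F9 | step 5 | (2S)-2-[4-(allyloxy)phenyl]-7-methoxy-5-(3-methylbut-2-en-1-yloxy)-2,3-dihydro-4H-chromen-4-one | COc1cc(OCC=C(C)C)c2c(c1)O[C@H](c1ccc(OCC=C)cc1)CC2=O
F10 | step 5 | (2S)-2-[4-(allyloxy)phenyl]-5-hydroxy-7-methoxy-8-(3-methylbut-2-en-1-yl)-2,3-dihydro-4H-chromen-4-one | COc1cc(O)c2c(c1CC=C(C)C)O[C@H](c1ccc(OCC=C)cc1)CC2=O
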